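You charge Q and Z in nearly equal amounts and want E.J, counted as a fraction of the Q charged.

    Q ⇌ E (K1 = 1.0, k1 = 0.11 h⁻¹)
    Z → J (k2 = 1.1 h⁻¹)
    E + J → E.J (k3 = 57 M⁻¹ h⁻¹)
    J → G (k4 = 0.049 h⁻¹)
    Z + E.J → Z.E.J (k5 = 0.74 M⁻¹ h⁻¹)

common to all: time 2.5 d
- violet: Q 0.072 M; Z 0.950 equiv (fed, over 50 h); all else is in the flask from the start; the feed brings no volume worth counting
- red: Q 0.072 M; Z 0.950 equiv (in portions, 2, over 50 h); first portion at the start, last at 50 h
- ochre: Q 0.072 M (fed, over 50 h); Z 0.950 equiv; all else is in the flask from the start; the feed brings no volume worth counting
- teal: Q 0.072 M; Z 0.950 equiv; everything together at the start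

- the flask that comes out highest in amount of E.J, in percent of the Q charged, or "all alike" when all lie within 1.5 percentage points (violet / red / ochre / teal / all alike)
- E.J at the end, in percent of the Q charged, violet
- E.J at the end, in percent of the Q charged, red
- E.J at the end, in percent of the Q charged, ochre
- E.J at the end, in percent of the Q charged, teal

Take violet, where Z, the limiting reagent at 0.950 equiv, trickles in. Z turns into J with a half-life of 0.63 h and Q relaxes with E with a half-life of 0.131 d, both far shorter than the 50 h feed. As a rough assumption of mine, and no more than that, I freeze E at half of whatever has not yet become E.J.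

You then watch J, which can go to E or to G. The two exits run equally when E stands at the break-even fraction 1.19%, the fraction of the charge at which capture by E (rate constant 57 M⁻¹ h⁻¹) matches decay to G (rate constant 0.049 h⁻¹). Above it, the part of J lost is roughly the break-even fraction divided by the fraction of E.

On that assumption, add that loss up while the unreacted part falls from the whole charge to 5.00%. You get twice the break-even fraction times ln(1/5.00%), a loss of 7.15%. I set the Z + E.J step aside, so my figure for violet is 87.8%, and the reckoning stops at this flask.

The forecast differs from me on violet. It gives 81% for violet, 79% for red, 42% for ochre and 76% for teal, with violet highest, because “slow Z feed does this, split Z does nearly as well”.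

The flasks end at 84.4% for violet, 78.6% for red, 37.4% for ochre and 72.2% for teal. So violet is highest, ahead of red by 5.8 percentage points, more than the 1.5 points margin.

Violet's 84.4% lies below my 87.8%, and with the Z + E.J step struck out violet gives 87.6%. My assumption on E does not hold in violet: at 2.08 d violet has less E, 6.18%, than Q, 12.6%. The G in violet at the end, 0.00458 M, is 6.37% of the charge, against the 7.15% reckoned from the break-even fraction. Take the neighbour, violet with 0.570 equiv of Z: the same fraction gives a loss of 2.01%, and that flask ends with G at 0.00156 M, which is 2.17% of the charge.

(The numbers of this flask are made up; the flask was simulated.)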